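**Assumptions (one line each).** The quinidine-derived cinchona thiourea is taken to give the 2S flavanone (check by CD; if the sense is reversed, the commercial quinine-derived pseudoenantiomer is used with no other change). TIPS = triisopropylsilyl, TES = triethylsilyl.

## Retrosynthetic overview

1. Target 21 ⇒ global desilylation of 20, which is cut at the C8–CH2 bond (sp2–sp3 Negishi) into 8-iodoflavanone 19 and chiral alkyl iodide 9.
2. The pyranone ring of 19 (the only ring built; rings A and B are bought) closes by a catalyst-controlled intramolecular oxa-Michael addition of alkylidene β-ketoester 17, followed by decarboxylation; this sets C2 (S).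
3. 17 ⇒ Knoevenagel condensation of A-ring β-ketoester 14 (from phloroacetophenone) with B-ring aldehyde 16.
4. 9 ⇒ Evans deconjugative α-prenylation of an N-senecioyl oxazolidinone (sets the side-chain stereocentre), then epoxidation of the prenyl alkene and hydride opening to the tertiary alcohol.

## Route

### Side-chain arm

**Step 1**
Reactants: 1, (S)-4-benzyloxazolidin-2-one; 2, 3-methylbut-2-enoyl chloride
Product: 3, (S)-4-benzyl-3-(3-methylbut-2-enoyl)oxazolidin-2-one
Conditions: n-BuLi, THF, −78 °C; then 2, −78 → 0 °C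
Reagents that add atoms: none (both partners are numbered reactants)
Why: N-acylation of the lithiated oxazolidinone by the acid chloride is fast and clean at low temperature.

**Step 2**
Reactants: 3; 4, prenyl bromide (1-bromo-3-methylbut-2-ene)
Product: 5, (S)-4-benzyl-3-[(2S)-5-methyl-2-(prop-1-en-2-yl)hex-4-enoyl]oxazolidin-2-one
Conditions: NaHMDS (1.0 equiv), THF, −78 °C; then 4, −78 → −40 °C
Reagents that add atoms: none
Why: Evans deconjugative α-alkylation: γ-deprotonation gives the chelated Z-dienolate, which is alkylated at the α-carbon on the face opposite the C4 benzyl group, setting the (S) centre (this becomes 2″R in the target) and leaving the isopropenyl group.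

**Step 3**
Reactants: 5
Product: 6, (S)-4-benzyl-3-[(2S)-3-(3,3-dimethyloxiran-2-yl)-2-(prop-1-en-2-yl)propanoyl]oxazolidin-2-one (mixture of oxirane epimers)
Conditions: mCPBA (1.05 equiv), NaHCO3, CH2Cl2, −20 → 0 °C
Reagents that add atoms: mCPBA, O=C(OO)c1cccc(Cl)c1
Why: Prilezhaev epoxidation prefers the electron-rich trisubstituted alkene over the 1,1-disubstituted isopropenyl group, which is also inductively deactivated by the adjacent acyl-bearing carbon; the oxirane centre is removed in the next step.

**Step 4**
Reactants: 6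
Product: 7, (S)-5-methyl-2-(prop-1-en-2-yl)hexane-1,5-diol
Conditions: LiBH4, MeOH (1 equiv), THF, 0 °C; then LiAlH4, 0 °C → rt (one pot)
Reagents that add atoms: none
Why: Reductive cleavage of the auxiliary gives the primary alcohol, and hydride opens the trisubstituted epoxide at its less hindered CH carbon to give the tertiary alcohol; the stereocentre is not involved.

**Step 5**
Reactants: 7
Product: 8, (S)-6-iodo-2-methyl-5-(prop-1-en-2-yl)hexan-2-ol
Conditions: PPh3, imidazole, I2 (premixed), CH2Cl2, 0 °C
Reagents that add atoms: iodine, II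
Why: Appel-type (Garegg–Samuelsson) iodination converts only the primary alcohol; the tertiary alcohol does not react and premixing avoids free I2 at the alkene.

**Step 6**
Reactants: 8
Product: 9, (S)-triethyl{[6-iodo-2-methyl-5-(prop-1-en-2-yl)hexan-2-yl]oxy}silane
Conditions: TESOTf, 2,6-lutidine, CH2Cl2, −78 → 0 °C
Reagents that add atoms: TESOTf, CC[Si](CC)(CC)OS(=O)(=O)C(F)(F)F
Why: Silyl triflate silylation of the tertiary alcohol masks the acidic OH (and blocks tetrahydropyran formation) before organometallic formation.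

### A-ring / flavanone arm

**Step 7**
Reactants: 10, 2′,4′,6′-trihydroxyacetophenone
Product: 11, 1-[2,6-dihydroxy-4-(triisopropylsilyloxy)phenyl]ethanone
Conditions: TIPSCl (1.05 equiv), imidazole, DMF, 0 °C
Reagents that add atoms: TIPSCl, CC(C)[Si](Cl)(C(C)C)C(C)C
Why: Selective silylation of the most acidic, non-chelated para hydroxyl; the two ortho hydroxyls are held back by hydrogen bonding to the ketone and by sterics.

**Step 8**
Reactants: 11
Product: 12, 1-[2-hydroxy-6-methoxy-4-(triisopropylsilyloxy)phenyl]ethanone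
Conditions: MeOH, PPh3, DIAD, THF, 0 °C → rt
Reagents that add atoms: methanol, CO
Why: Mitsunobu etherification under neutral conditions (silyl ether safe) stops at the mono-methyl ether because the remaining hydroxyl is strongly chelated to the carbonyl.

**Step 9**
Reactants: 12
Product: 13, 1-[2-hydroxy-3-iodo-6-methoxy-4-(triisopropylsilyloxy)phenyl]ethanone
Conditions: BnMe3N·ICl2 (1.0 equiv), NaHCO3, CH2Cl2/MeOH, rt
Reagents that add atoms: benzyltrimethylammonium dichloroiodate, C[N+](C)(C)Cc1ccccc1.Cl[I-]Cl
Why: Electrophilic aromatic iodination with this reagent is directed ortho to the free chelated phenol, placing iodine at the carbon that becomes C8.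

**Step 10**
Reactants: 13
Product: 14, tert-butyl 3-[2-hydroxy-3-iodo-6-methoxy-4-(triisopropylsilyloxy)phenyl]-3-oxopropanoate
Conditions: LiHMDS (3.3 equiv), THF, −78 °C; Boc2O (1.1 equiv), −78 → 0 °C
Reagents that add atoms: Boc2O, CC(C)(C)OC(=O)OC(=O)OC(C)(C)C
Why: Claisen-type C-acylation of the phenoxide/enolate dianion; any aryl carbonate formed first converges on the same product by Baker–Venkataraman-type O→C transfer, and the tert-butyl ester resists lactonisation to a 4-hydroxycoumarin.

**Step 11**
Reactants: 15, 2,4-dihydroxybenzaldehyde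
Product: 16, 2,4-bis(triisopropylsilyloxy)benzaldehyde
Conditions: TIPSOTf (2.4 equiv), 2,6-lutidine, CH2Cl2, 0 °C → rt
Reagents that add atoms: TIPSOTf, CC(C)[Si](C(C)C)(C(C)C)OS(=O)(=O)C(F)(F)F
Why: Exhaustive silylation (the triflate overcomes the chelated ortho OH) gives ethers that tolerate acid and Pd and are later removed by fluoride.

**Step 12**
Reactants: 14; 16
Product: 17, tert-butyl 3-[2,4-bis(triisopropylsilyloxy)phenyl]-2-[2-hydroxy-3-iodo-6-methoxy-4-(triisopropylsilyloxy)benzoyl]prop-2-enoate (mainly one alkene isomer)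
Conditions: piperidine (20 mol%), AcOH (20 mol%), 4 Å MS, toluene, rt; quick silica filtration
Reagents that add atoms: none
Why: Knoevenagel condensation of the active methylene with the aldehyde under mild piperidinium acetate catalysis gives the doubly activated Michael acceptor without closing the ring.

**Step 13 (key ring closure)**
Reactants: 17
Product: 18, tert-butyl (2S)-2-[2,4-bis(triisopropylsilyloxy)phenyl]-8-iodo-5-methoxy-4-oxo-7-(triisopropylsilyloxy)chromane-3-carboxylate (C3 epimers/enol)
Conditions: quinidine-derived 3,5-bis(trifluoromethyl)phenyl thiourea (9-amino-9-deoxy-epi-quinidine type, 10–20 mol%), toluene, −25 °C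
Reagents that add atoms: none
Why: Asymmetric intramolecular oxa-Michael addition (6-endo): the thiourea binds the β-ketoester while the quinuclidine activates the phenol, so the oxygen adds to one face of the alkylidene and sets C2 as S.

**Step 14**
Reactants: 18
Product: 19, (2S)-2-[2,4-bis(triisopropylsilyloxy)phenyl]-8-iodo-5-methoxy-7-(triisopropylsilyloxy)chroman-4-one
Conditions: TsOH·H2O, toluene, 80 °C (same flask as Step 13)
Reagents that add atoms: none
Why: Acid-mediated tert-butyl ester cleavage and decarboxylation of the β-keto acid removes the activating group without the base that would cause retro-oxa-Michael racemisation; aryl TIPS ethers survive.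

### Union and endgame

**Step 15**
Reactants: 9 (1.5 equiv); 19
Product: 20, (2S)-2-[2,4-bis(triisopropylsilyloxy)phenyl]-5-methoxy-8-[(2R)-5-methyl-2-(prop-1-en-2-yl)-5-(triethylsilyloxy)hexyl]-7-(triisopropylsilyloxy)chroman-4-one
Conditions: 9, t-BuLi (2.1 equiv), Et2O, −78 °C; ZnCl2 (THF), −78 °C → rt; then 19, Pd(OAc)2 (5 mol%), SPhos (10 mol%), THF/NMP, rt → 45 °C
Reagents that add atoms: none
Why: Negishi sp3–sp2 cross-coupling: the non-basic alkylzinc tolerates the ketone and the C2 centre, and the bulky biarylphosphine favours reductive elimination over β-hydride elimination; neither stereocentre is touched, and the minor 2R diastereomer from Step 13 is removed here by chromatography.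

**Step 16**
Reactants: 20
Product: 21, (2S)-2-(2,4-dihydroxyphenyl)-7-hydroxy-8-[(2R)-5-hydroxy-5-methyl-2-(prop-1-en-2-yl)hexyl]-5-methoxychroman-4-one (target, CID 44563198)
Conditions: TBAF/AcOH (1:1, excess), THF, 0 °C → rt
Reagents that add atoms: none
Why: Buffered fluoride desilylation removes the three aryl TIPS ethers and the tertiary TES ether without strong acid (which would cyclise the phenol onto the isopropenyl group or dehydrate the tertiary alcohol) or free base (which would racemise C2).

## Compound list

1 | (S)-4-benzyloxazolidin-2-one | O=C1N[C@@H](Cc2ccccc2)CO1 | starting material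
2 | 3-methylbut-2-enoyl chloride | CC(C)=CC(=O)Cl | starting material
3 | (S)-4-benzyl-3-(3-methylbut-2-enoyl)oxazolidin-2-one | CC(C)=CC(=O)N1[C@@H](Cc2ccccc2)COC1=O | intermediate
4 | prenyl bromide | CC(C)=CCBr | starting material
5 | (S)-4-benzyl-3-[(2S)-5-methyl-2-(prop-1-en-2-yl)hex-4-enoyl]oxazolidin-2-one | C=C(C)[C@H](CC=C(C)C)C(=O)N1[C@@H](Cc2ccccc2)COC1=O | intermediate
6 | epoxy imide (oxirane epimers) | C=C(C)[C@H](CC1OC1(C)C)C(=O)N1[C@@H](Cc2ccccc2)COC1=O | intermediate
7 | (S)-5-methyl-2-(prop-1-en-2-yl)hexane-1,5-diol | C=C(C)[C@H](CCC(C)(C)O)CO | intermediate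
8 | (S)-6-iodo-2-methyl-5-(prop-1-en-2-yl)hexan-2-ol | C=C(C)[C@H](CCC(C)(C)O)CI | intermediate
9 | (S)-triethyl{[6-iodo-2-methyl-5-(prop-1-en-2-yl)hexan-2-yl]oxy}silane | C=C(C)[C@H](CCC(C)(C)O[Si](CC)(CC)CC)CI | intermediate
10 | 2′,4′,6′-trihydroxyacetophenone | CC(=O)c1c(O)cc(O)cc1O | starting material
11 | 1-[2,6-dihydroxy-4-(TIPS-oxy)phenyl]ethanone | CC(=O)c1c(O)cc(O[Si](C(C)C)(C(C)C)C(C)C)cc1O | intermediate
12 | 1-[2-hydroxy-6-methoxy-4-(TIPS-oxy)phenyl]ethanone | CC(=O)c1c(O)cc(O[Si](C(C)C)(C(C)C)C(C)C)cc1OC | intermediate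
13 | 1-[2-hydroxy-3-iodo-6-methoxy-4-(TIPS-oxy)phenyl]ethanone | CC(=O)c1c(O)c(I)c(O[Si](C(C)C)(C(C)C)C(C)C)cc1OC | intermediate
14 | tert-butyl 3-[2-hydroxy-3-iodo-6-methoxy-4-(TIPS-oxy)phenyl]-3-oxopropanoate | CC(C)(C)OC(=O)CC(=O)c1c(O)c(I)c(O[Si](C(C)C)(C(C)C)C(C)C)cc1OC | intermediate
15 | 2,4-dihydroxybenzaldehyde | O=Cc1ccc(O)cc1O | starting material
16 | 2,4-bis(TIPS-oxy)benzaldehyde | O=Cc1ccc(O[Si](C(C)C)(C(C)C)C(C)C)cc1O[Si](C(C)C)(C(C)C)C(C)C | intermediate
17 | alkylidene β-ketoester | CC(C)(C)OC(=O)C(=Cc1ccc(O[Si](C(C)C)(C(C)C)C(C)C)cc1O[Si](C(C)C)(C(C)C)C(C)C)C(=O)c1c(O)c(I)c(O[Si](C(C)C)(C(C)C)C(C)C)cc1OC | intermediate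
18 | tert-butyl (2S)-8-iodo-flavanone-3-carboxylate | Ic1c(O[Si](C(C)C)(C(C)C)C(C)C)cc(OC)c2c1O[C@H](c1ccc(O[Si](C(C)C)(C(C)C)C(C)C)cc1O[Si](C(C)C)(C(C)C)C(C)C)C(C(=O)OC(C)(C)C)C2=O | intermediate
19 | (2S)-2-[2,4-bis(TIPS-oxy)phenyl]-8-iodo-5-methoxy-7-(TIPS-oxy)chroman-4-one | Ic1c(O[Si](C(C)C)(C(C)C)C(C)C)cc(OC)c2c1O[C@H](c1ccc(O[Si](C(C)C)(C(C)C)C(C)C)cc1O[Si](C(C)C)(C(C)C)C(C)C)CC2=O | intermediate
20 | tetrasilyl-protected target (2S,2″R) | C=C(C)[C@H](CCC(C)(C)O[Si](CC)(CC)CC)Cc1c(O[Si](C(C)C)(C(C)C)C(C)C)cc(OC)c2c1O[C@H](c1ccc(O[Si](C(C)C)(C(C)C)C(C)C)cc1O[Si](C(C)C)(C(C)C)C(C)C)CC2=O | intermediate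
21 | (2S)-2-(2,4-dihydroxyphenyl)-7-hydroxy-8-[(2R)-5-hydroxy-5-methyl-2-(prop-1-en-2-yl)hexyl]-5-methoxychroman-4-one | C=C(C)[C@H](CCC(C)(C)O)Cc1c(O)cc(OC)c2c1O[C@H](c1ccc(O)cc1O)CC2=O | target

## Step count

Total steps: 16.
Longest linear sequence: 9 (Steps 7, 8, 9, 10, 12, 13, 14, 15, 16). The side-chain arm is 6 steps (1–6) and joins at Step 15; the B-ring arm is 1 step (11) and joins at Step 12.

## Three steps most likely to fail, with fallbacks

1. **Step 15 (Negishi coupling).** The iodide is di-ortho-substituted and the alkylzinc is β-branched and homoallylic, so β-hydride elimination or simple reduction of the iodide may win. Fallback: attach the side chain first by alkylating the aryllithium from directed ortho-metalation of 1-methoxy-3,5-bis(methoxymethoxy)benzene (between the two OMOM groups) with the primary triflate corresponding to 9, then build the β-ketoester and flavanone on that arene.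

2. **Step 13 (asymmetric oxa-Michael).** The phenol is flanked by iodine, the aryl ketone is di-ortho-substituted and the B-ring carries a bulky ortho-OTIPS, so rate or ee may be poor; acid in Step 14 could also erode ee or cause protodeiodination. Fallback: set C2 by an asymmetric acetate aldol of ketone 13 with aldehyde 16 to the (R)-β-hydroxy ketone, then close the ring by Mitsunobu etherification with inversion.

3. **Step 9 (iodination regiochemistry).** Iodination could occur at C5′ (para to the phenol) or twice. Fallback: make the iodoarene by symmetry instead: directed ortho-metalation/iodination of 1-methoxy-3,5-bis(methoxymethoxy)benzene, MOM removal, then MgCl2/Et3N/paraformaldehyde ortho-formylation (both open positions are equivalent) and aldol/oxidation to the β-ketoester.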